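**Retrosynthetic overview**
1. Target acid 9 ⇐ methyl ester 7, by a late, non-epimerising ester cleavage.
2. 7 ⇐ open-chain 2'-hydroxyaryl (2E)-enone 6, by forming the C2–O bond: an enantioselective 6-endo oxa-Michael closure that builds the only new ring (the dihydropyranone) and sets C2.
3. 6 ⇐ aryl–C(O) bond: aryl Grignard from methyl 4-hydroxy-3-iodobenzoate 3 plus (2E,6E)-farnesal 2, then oxidation. The farnesyl unit brings all side-chain carbons and both E-alkenes.
4. 2 ⇐ (2E,6E)-farnesol 1. The benzene ring is bought; the pyranone ring is closed in step 4.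

Assumption: trans,trans-farnesol (≥96 % 2E,6E) and methyl 4-hydroxy-3-iodobenzoate are bought as such.
Assumption: the sense of induction of the new step 4 cannot be predicted with certainty, so the catalyst enantiomer (from D- or L-tert-leucinol) that gives (S)-7 is fixed in a first analytical run (chiral HPLC, ECD/VCD) and used throughout.

**Step 1**
Reactants: 1 (2E,6E)-farnesol
Product: 2 (2E,6E)-farnesal
Conditions: TEMPO (0.1 equiv), PhI(OAc)2 (1.1 equiv), MeCN/aq pH 7 phosphate buffer, 0 °C to rt
Reagents that add atoms: none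
Why: Oxoammonium (TEMPO/BAIB) oxidation of a primary allylic alcohol stops at the enal under buffered conditions, leaves the isolated trisubstituted alkenes alone and does not isomerise the 2E double bond.

**Step 2**
Reactants: 3 methyl 4-hydroxy-3-iodobenzoate; 2 (2E,6E)-farnesal
Product: 5 methyl 4-hydroxy-3-[(2E,6E)-1-hydroxy-3,7,11-trimethyldodeca-2,6,10-trien-1-yl]benzoate (racemic at the carbinol carbon), via aryl Grignard dianion 4 (not isolated)
Conditions: 3 (1.2 equiv), MeMgCl (1.2 equiv), LiCl, THF, −20 °C; iPrMgCl·LiCl (1.3 equiv), −20 °C, 1 h; then 2 (1.0 equiv), −20 to 0 °C; sat. aq NH4Cl; crude 5 used at once (no acid, no heat)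
Reagents that add atoms: none
Why: Iodine–magnesium exchange on the pre-deprotonated iodophenol gives the aryl Grignard at −20 °C, where the phenoxide-deactivated methyl ester is inert, and it adds 1,2 to the enal (Grignard addition); the carbinol centre is formed racemic and is erased in step 3.

**Step 3**
Reactants: 5 methyl 4-hydroxy-3-[(2E,6E)-1-hydroxy-3,7,11-trimethyldodeca-2,6,10-trien-1-yl]benzoate
Product: 6 methyl 4-hydroxy-3-[(2E,6E)-3,7,11-trimethyldodeca-2,6,10-trienoyl]benzoate
Conditions: activated MnO2 (15 equiv), CH2Cl2, rt; filter through Celite; fast chromatography on neutral silica (removes any cyclised material)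
Reagents that add atoms: none
Why: MnO2 oxidises only the benzylic-allylic alcohol and keeps the 2E geometry, and the O–H···O=C hydrogen bond of the product holds the phenol away from the β-carbon, so 6 does not cyclise without base.

**Step 4**
Reactants: 6 methyl 4-hydroxy-3-[(2E,6E)-3,7,11-trimethyldodeca-2,6,10-trienoyl]benzoate
Product: 7 methyl (2S)-2-[(3E)-4,8-dimethylnona-3,7-dien-1-yl]-2-methyl-4-oxo-3,4-dihydro-2H-chromene-6-carboxylate
Conditions: bifunctional iminophosphorane catalyst (10 mol %) N-[3,3-dimethyl-1-{[tris(4-methoxyphenyl)-λ5-phosphanylidene]amino}butan-2-yl]-N'-[3,5-bis(trifluoromethyl)phenyl]thiourea (the enantiomer that delivers (S)-7, see assumption), toluene (0.1 M), −20 to 0 °C; stopped at about 95 % conversion by passing cold through a short silica pad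
Reagents that add atoms: none
Why: Proposed new method: iminophosphorane (superbase/thiourea)-catalysed enantioselective 6-endo-trig oxa-Michael closure of a 2'-hydroxyaryl β-methyl-β-alkyl enone, an unactivated acceptor that gives a fully alkyl-substituted C–O stereocentre. The catalyst deprotonates the acidic phenol, which in neutral 6 is locked on the carbonyl and cannot reach Cβ, so no background reaction is expected. The thiourea binds the enone carbonyl of the chiral phosphonium phenoxide ion pair, the phenoxide adds to one face of Cβ, and the P–N–H+ unit protonates the enolate. Because the 2E geometry is fixed and no base strong enough for γ-deprotonation is present, face selection alone sets C2 as (S), with no need to tell CH3 from CH2R by size; low temperature and an early stop keep retro-oxa-Michael from eroding ee. The closest known reaction type is the tertiary-amine/(thio)urea- or iminophosphorane-catalysed intramolecular oxa-Michael addition giving 2-monosubstituted chromanones, flavanones or O-heterocycles from activated acceptors, together with iminophosphorane-catalysed conjugate additions to β,β-disubstituted acceptors.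

**Step 5**
Reactants: 7 methyl (2S)-2-[(3E)-4,8-dimethylnona-3,7-dien-1-yl]-2-methyl-4-oxo-3,4-dihydro-2H-chromene-6-carboxylate
Product: 9 (2S)-2-[(3E)-4,8-dimethylnona-3,7-dien-1-yl]-2-methyl-4-oxo-3,4-dihydro-2H-chromene-6-carboxylic acid (target), via trimethylstannyl ester 8 (not isolated)
Conditions: Me3SnOH (5 equiv), ClCH2CH2Cl, 70 °C; then cold 1 M aq HCl wash
Reagents that add atoms: trimethyltin hydroxide, C[Sn](C)(C)O
Why: Tin-mediated ester hydrolysis delivers hydroxide to the ester carbonyl under nearly neutral conditions that spare E1cB-labile groups, so the chromanone is not opened by retro-oxa-Michael, C2 stays (S) and the alkenes are untouched.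

**Compound list**
1 | (2E,6E)-farnesol | OC/C=C(C)/CC/C=C(C)/CCC=C(C)C | starting material
2 | (2E,6E)-farnesal | O=C/C=C(C)/CC/C=C(C)/CCC=C(C)C | intermediate
3 | methyl 4-hydroxy-3-iodobenzoate | COC(=O)c1ccc(O)c(I)c1 | starting material
4 | chloromagnesium 2-(chloromagnesio)-4-(methoxycarbonyl)phenoxide (aryl Grignard dianion, not isolated) | COC(=O)c1ccc(O[Mg]Cl)c([Mg]Cl)c1 | intermediate
5 | methyl 4-hydroxy-3-[(2E,6E)-1-hydroxy-3,7,11-trimethyldodeca-2,6,10-trien-1-yl]benzoate (racemic carbinol) | COC(=O)c1ccc(O)c(c1)C(O)/C=C(C)/CC/C=C(C)/CCC=C(C)C | intermediate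
6 | methyl 4-hydroxy-3-[(2E,6E)-3,7,11-trimethyldodeca-2,6,10-trienoyl]benzoate | COC(=O)c1ccc(O)c(c1)C(=O)/C=C(C)/CC/C=C(C)/CCC=C(C)C | intermediate
7 | methyl (2S)-2-[(3E)-4,8-dimethylnona-3,7-dien-1-yl]-2-methyl-4-oxo-3,4-dihydro-2H-chromene-6-carboxylate | CC(C)=CCC/C(C)=C/CC[C@@]1(C)CC(=O)c2cc(C(=O)OC)ccc2O1 | intermediate
8 | trimethylstannyl (2S)-2-[(3E)-4,8-dimethylnona-3,7-dien-1-yl]-2-methyl-4-oxo-3,4-dihydro-2H-chromene-6-carboxylate (not isolated) | CC(C)=CCC/C(C)=C/CC[C@@]1(C)CC(=O)c2cc(C(=O)O[Sn](C)(C)C)ccc2O1 | intermediate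
9 | (2S)-2-[(3E)-4,8-dimethylnona-3,7-dien-1-yl]-2-methyl-4-oxo-3,4-dihydro-2H-chromene-6-carboxylic acid | CC(C)=CCC/C(C)=C/CC[C@@]1(C)CC(=O)c2cc(C(=O)O)ccc2O1 | target

**Totals**
Total step count: 5. Longest linear sequence: 5 steps (1 → 2 → 5 → 6 → 7 → 9).

**Steps most likely to fail**

Step 4 (new asymmetric oxa-Michael; risks are low rate, low ee, or ee erosion by reversibility). The fallback uses known chemistry, sets out from 6 and comes back at 7. Enone 6 is cyclised with K2CO3 in MeOH at rt (ordinary base-mediated oxa-Michael, as in the second half of a Kabbe chromanone synthesis) to give the racemic methyl ester F1. Preparative chiral SFC on an amylose carbamate phase with CO2/MeOH then delivers (S)-ester 7, and the separated (R)-enantiomer F2 is set aside or re-equilibrated with base and resolved again.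

Step 2 (Grignard formation on an unprotected iodophenol ester; diol 5 can lose water to an o-quinone methide and close to a 2H-chromene). The fallback sets out from 2 (with 3) and comes back at 6, bypassing 5 and step 3. Farnesal 2 is oxidised under Pinnick conditions (NaClO2, NaH2PO4, 2-methyl-2-butene, t-BuOH/H2O) to (2E,6E)-farnesoic acid F3. This is esterified with phenol 3 (DCC, cat. DMAP, CH2Cl2, 0 °C) to the aryl ester methyl 3-iodo-4-{[(2E,6E)-3,7,11-trimethyldodeca-2,6,10-trienoyl]oxy}benzoate F4. Iodine–magnesium exchange with iPrMgCl·LiCl in THF at −78 °C gives the ortho-magnesiated aryl ester F5. On warming to 0 °C the acyl group shifts from O to the ortho carbon (anionic Fries type), and aqueous NH4Cl gives 6.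

Step 5 (ester cleavage without retro-oxa-Michael racemisation at C2). The fallback sets out from 7 and comes back at 9. Instead of attacking the acyl carbon with an oxygen nucleophile, the O–CH3 bond is cut by SN2: anhydrous LiI (5 equiv) in EtOAc at reflux in the dark gives the lithium carboxylate F6, so no oxygen base meets the chromanone. A cold dilute HCl wash then gives 9.

**Further compounds**
F1 | step 4 | racemic methyl 2-[(3E)-4,8-dimethylnona-3,7-dien-1-yl]-2-methyl-4-oxo-3,4-dihydro-2H-chromene-6-carboxylate | CC(C)=CCC/C(C)=C/CCC1(C)CC(=O)c2cc(C(=O)OC)ccc2O1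
F2 | step 4 | methyl (2R)-2-[(3E)-4,8-dimethylnona-3,7-dien-1-yl]-2-methyl-4-oxo-3,4-dihydro-2H-chromene-6-carboxylate | CC(C)=CCC/C(C)=C/CC[C@]1(C)CC(=O)c2cc(C(=O)OC)ccc2O1
F3 | step 2 | (2E,6E)-farnesoic acid | OC(=O)/C=C(C)/CC/C=C(C)/CCC=C(C)C
F4 | step 2 | methyl 3-iodo-4-{[(2E,6E)-3,7,11-trimethyldodeca-2,6,10-trienoyl]oxy}benzoate | COC(=O)c1ccc(OC(=O)/C=C(C)/CC/C=C(C)/CCC=C(C)C)c(I)c1
F5 | step 2 | methyl 3-(chloromagnesio)-4-{[(2E,6E)-3,7,11-trimethyldodeca-2,6,10-trienoyl]oxy}benzoate | COC(=O)c1ccc(OC(=O)/C=C(C)/CC/C=C(C)/CCC=C(C)C)c([Mg]Cl)c1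
F6 | step 5 | lithium (2S)-2-[(3E)-4,8-dimethylnona-3,7-dien-1-yl]-2-methyl-4-oxo-3,4-dihydro-2H-chromene-6-carboxylate | CC(C)=CCC/C(C)=C/CC[C@@]1(C)CC(=O)c2cc(C(=O)[O-])ccc2O1.[Li+]
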